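**Strategy**

The target is read as a 7,8-dioxygenated naphthalene-2-carbonyl compound to which aryl and hydrogen have been added across C1–C2. Ring B has only C1 and C2 as sp3 atoms and keeps C3=C4 conjugated to ring A. The key step therefore adds 4-benzyloxy-3-methoxyphenyllithium to C1 of a flat 7-benzyloxy-8-methoxy-2-naphthyl oxazoline carrying an (S)-tert-butyl group. It forms the C1–aryl bond, then the C2–H bond, and sets both stereocentres without closing a ring, so no bond is ever made at the hindered C8a. The naphthalene is built from a benzaldehyde by olefination and Friedel–Crafts closure at C4a; the C3 formyl group is added last.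

Key step: step 10

Numbering used: C1 carries the aryl group, C2 the acetoxymethyl group, C3 the formyl group; ring B is C1–C4, C4a, C8a; ring A is C4a–C8a with O7 and O8.

Assumption: the aryllithium is taken to add to the naphthalene face anti to the tert-butyl group of the (S)-oxazoline, which gives the 1S centre; if the sense proved opposite, (R)-tert-leucinol would be used with no other change.

Step 1
Reactants: 1 2,3-dihydroxybenzaldehyde
Product: 2 3-(benzyloxy)-2-hydroxybenzaldehyde
Conditions: NaH (2.2 equiv), DMF, 0 °C → rt; BnBr (1.0 equiv)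
Reagents that add atoms: benzyl bromide, BrCc1ccccc1
Why: Williamson etherification of the dianion, in which the O2 phenoxide is conjugated with the ortho formyl group and the more basic O3 phenoxide is therefore benzylated selectively.

Step 2
Reactants: 2 3-(benzyloxy)-2-hydroxybenzaldehyde
Product: 3 3-(benzyloxy)-2-methoxybenzaldehyde
Conditions: MeI, K2CO3, DMF, rt
Reagents that add atoms: iodomethane, CI
Why: Williamson O-methylation of the remaining phenol, which has no competing nucleophilic site.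

Step 3
Reactants: 4 triethyl phosphonoacetate; 5 bromoacetaldehyde diethyl acetal
Product: 6 ethyl 2-(diethoxyphosphoryl)-4,4-diethoxybutanoate
Conditions: NaH, DMF, 0 °C; then 5, NaI (cat.), 100 °C
Reagents that add atoms: none
Why: SN2 C-alkylation of the stabilised phosphonoacetate anion; the sluggish β-dialkoxy bromide is helped by hot DMF and iodide (Finkelstein) catalysis.

Step 4
Reactants: 3 3-(benzyloxy)-2-methoxybenzaldehyde; 6 ethyl 2-(diethoxyphosphoryl)-4,4-diethoxybutanoate
Product: 7 ethyl (E)-2-[3-(benzyloxy)-2-methoxybenzylidene]-4,4-diethoxybutanoate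
Conditions: NaH, THF, 0 °C → rt
Reagents that add atoms: none
Why: Horner–Wadsworth–Emmons olefination, in which an α-substituted phosphonoacetate and an aromatic aldehyde should give mainly the E isomer, with the aryl group trans to the ester and so cis to the acetal arm that must reach the ring.

Step 5
Reactants: 7 ethyl (E)-2-[3-(benzyloxy)-2-methoxybenzylidene]-4,4-diethoxybutanoate
Product: 9 ethyl 7-(benzyloxy)-8-methoxy-2-naphthoate, via ethoxy dihydronaphthalene 8 (not isolated)
Conditions: TsOH·H2O (0.2 equiv), toluene, 80 °C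
Reagents that add atoms: none
Why: Acid-promoted Friedel–Crafts (Bradsher-type) cyclisation: the oxocarbenium ion from the acetal attacks the only free ortho carbon, which is para to the benzyloxy group, forming C4–C4a, and the benzylic ether 8 then loses ethanol to aromatise.

Step 6
Reactants: 9 ethyl 7-(benzyloxy)-8-methoxy-2-naphthoate
Product: 10 7-(benzyloxy)-8-methoxy-2-naphthoic acid
Conditions: LiOH·H2O, THF/MeOH/H2O, 50 °C; then aq. HCl
Reagents that add atoms: lithium hydroxide, [Li+].[OH-]
Why: Saponification of an unhindered aryl ester; the ethers are inert to hydroxide.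

Step 7
Reactants: 10 7-(benzyloxy)-8-methoxy-2-naphthoic acid; 11 (S)-tert-leucinol
Product: 13 (S)-7-(benzyloxy)-N-(1-hydroxy-3,3-dimethylbutan-2-yl)-8-methoxy-2-naphthamide, via acid chloride 12 (not isolated)
Conditions: (COCl)2, DMF (cat.), CH2Cl2, 0 °C → rt; evaporate; 11, Et3N, CH2Cl2, 0 °C → rt
Reagents that add atoms: none
Why: Amide formation through the acid chloride (Schotten–Baumann-type acylation), with the amine acylated in preference to the neopentyl-like primary alcohol.

Step 8
Reactants: 13 (S)-7-(benzyloxy)-N-(1-hydroxy-3,3-dimethylbutan-2-yl)-8-methoxy-2-naphthamide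
Product: 15 (S)-2-[7-(benzyloxy)-8-methoxynaphthalen-2-yl]-4-tert-butyl-4,5-dihydrooxazole, via mesylate 14 (not isolated)
Conditions: MsCl, Et3N, CH2Cl2, 0 °C → 40 °C
Reagents that add atoms: none
Why: Cyclodehydration by O-mesylation and 5-exo-tet displacement by the amide oxygen at the primary carbon, which leaves the tert-butyl-bearing stereocentre untouched.

Step 9
Reactants: 16 4-bromo-2-methoxyphenol
Product: 17 1-(benzyloxy)-4-bromo-2-methoxybenzene
Conditions: BnBr, K2CO3, DMF, rt
Reagents that add atoms: benzyl bromide, BrCc1ccccc1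
Why: Williamson O-benzylation of a simple phenol.

Step 10
Reactants: 15 (S)-2-[7-(benzyloxy)-8-methoxynaphthalen-2-yl]-4-tert-butyl-4,5-dihydrooxazole; 17 1-(benzyloxy)-4-bromo-2-methoxybenzene
Product: 21 (S)-2-[(1S,2S)-7-(benzyloxy)-1-[4-(benzyloxy)-3-methoxyphenyl]-8-methoxy-1,2-dihydronaphthalen-2-yl]-4-tert-butyl-4,5-dihydrooxazole, via aryllithium 18 (not isolated), via lithium azaenolate 19 (not isolated), via cis C2 epimer 20 (not isolated)
Conditions: 17 (1.6 equiv), t-BuLi (3.0 equiv), THF, –78 °C; add 15, –78 → –40 °C, argon; MeOH (5 equiv), –78 °C → rt; aq. NH4Cl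
Reagents that add atoms: none
Why: Bromine–lithium exchange with two equivalents of t-BuLi (the second destroys t-BuBr, so no alkyl halide is left to alkylate the azaenolate) gives aryllithium 18, which binds the oxazoline nitrogen of the s-cis N=C–C2=C1 conformer and hands its aryl group to C1 through a cyclic transition state; the lithium azaenolate 19 so formed stays conjugated with C3=C4 and the untouched benzenoid ring A, and protonation at C2 completes a net aryl–H addition across C1–C2. The closest known reaction type is the dearomatising conjugate addition of organolithiums, aryllithiums included, to chiral 2-naphthyl oxazolines with trapping of the azaenolate. No ring is closed: ring B simply changes from aromatic to 1,2-dihydro. C1 is controlled by the (S)-tert-butyl group on C4 of the oxazoline, which should force the nitrogen-bound aryllithium onto the opposite face; C2 is controlled first by protonation anti to the pseudoaxial aryl group (expected to give cis epimer 20) and then by LiOMe-mediated equilibration of the acidic allylic C2–H to the more stable 1,2-trans isomer 21. The step needs C1 regioselectivity and facial selectivity, secured because C1 is the only site whose attack leaves ring A aromatic, no leaving group invites substitution, the ether groups are inert at –78 °C, and the peri clash with the C8 methoxy group eases once C1 is sp3 with a pseudoaxial aryl group.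

Step 11
Reactants: 21 (S)-2-[(1S,2S)-7-(benzyloxy)-1-[4-(benzyloxy)-3-methoxyphenyl]-8-methoxy-1,2-dihydronaphthalen-2-yl]-4-tert-butyl-4,5-dihydrooxazole
Product: 23 (4S)-2-[(1S,2S)-7-(benzyloxy)-1-[4-(benzyloxy)-3-methoxyphenyl]-8-methoxy-1,2-dihydronaphthalen-2-yl]-4-tert-butyl-3-methyloxazolidine (epimers at the aminal carbon), via oxazolinium triflate 22 (not isolated)
Conditions: MeOTf (1.2 equiv), CH2Cl2, 0 °C → rt; then NaBH4, THF/MeOH (4:1), 0 °C
Reagents that add atoms: methyl trifluoromethanesulfonate, COS(=O)(=O)C(F)(F)F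
Why: N-methylation of the oxazoline nitrogen (the only good nucleophile present) gives an iminium-type salt that borohydride reduces at the ring carbon to the N,O-acetal; neither reagent touches the styrene, the ethers or C2.

Step 12
Reactants: 23 (4S)-2-[(1S,2S)-7-(benzyloxy)-1-[4-(benzyloxy)-3-methoxyphenyl]-8-methoxy-1,2-dihydronaphthalen-2-yl]-4-tert-butyl-3-methyloxazolidine
Product: 25 [(1S,2S)-7-(benzyloxy)-1-[4-(benzyloxy)-3-methoxyphenyl]-8-methoxy-1,2-dihydronaphthalen-2-yl]methanol, via aldehyde 24 (not isolated)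
Conditions: oxalic acid, THF/H2O (4:1), rt; NaHCO3 work-up, crude used at once; NaBH4, MeOH, 0 °C
Reagents that add atoms: water, O
Why: Mild acid hydrolysis of the N,O-acetal frees the β,γ-unsaturated aldehyde, which is reduced immediately (borohydride carbonyl reduction) before it can epimerise at C2 or move C3=C4 into conjugation.

Step 13
Reactants: 25 [(1S,2S)-7-(benzyloxy)-1-[4-(benzyloxy)-3-methoxyphenyl]-8-methoxy-1,2-dihydronaphthalen-2-yl]methanol
Product: 26 [(1S,2S)-7-(benzyloxy)-1-[4-(benzyloxy)-3-methoxyphenyl]-8-methoxy-1,2-dihydronaphthalen-2-yl]methyl acetate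
Conditions: Ac2O, pyridine, DMAP (cat.), CH2Cl2, 0 °C → rt
Reagents that add atoms: acetic anhydride, CC(=O)OC(C)=O
Why: DMAP-catalysed O-acetylation of a primary alcohol, which installs the acetate of the target and shields the hydroxyl from the chloroiminium reagent of the next step.

Step 14
Reactants: 26 [(1S,2S)-7-(benzyloxy)-1-[4-(benzyloxy)-3-methoxyphenyl]-8-methoxy-1,2-dihydronaphthalen-2-yl]methyl acetate
Product: 28 [(1S,2R)-7-(benzyloxy)-1-[4-(benzyloxy)-3-methoxyphenyl]-3-formyl-8-methoxy-1,2-dihydronaphthalen-2-yl]methyl acetate, via iminium salt 27 (not isolated)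
Conditions: POCl3 (2 equiv), DMF (5 equiv), ClCH2CH2Cl, 0 → 60 °C; then aq. NaOAc, rt
Reagents that add atoms: N,N-dimethylformamide, CN(C)C=O; water, O
Why: Vilsmeier–Haack formylation of an electron-rich cyclic styrene: attack at C3 gives a C4 benzylic cation stabilised through C4a by the para O7, loss of the C3 proton restores C3=C4, and hydrolysis gives the enal; the veratrole-type rings are much weaker nucleophiles and C1 and C2 are not involved.

Step 15
Reactants: 28 [(1S,2R)-7-(benzyloxy)-1-[4-(benzyloxy)-3-methoxyphenyl]-3-formyl-8-methoxy-1,2-dihydronaphthalen-2-yl]methyl acetate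
Product: 29 [(1S,2R)-3-formyl-7-hydroxy-1-(4-hydroxy-3-methoxyphenyl)-8-methoxy-1,2-dihydronaphthalen-2-yl]methyl acetate (CNP0489020.1)
Conditions: BCl3 (1 M in CH2Cl2, 5 equiv), pentamethylbenzene (8 equiv), CH2Cl2, –78 °C; quench CHCl3/MeOH at –78 °C
Reagents that add atoms: none
Why: Lewis-acid cleavage of aryl benzyl ethers, with pentamethylbenzene trapping the benzyl cations by Friedel–Crafts alkylation; at –78 °C the enal, the acetate, the methyl ethers and both stereocentres should be left alone, and hydrogenolysis, which would reduce C3=C4, is avoided.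

**Compound list**

1 | 2,3-dihydroxybenzaldehyde | O=Cc1cccc(O)c1O | starting material
2 | 3-(benzyloxy)-2-hydroxybenzaldehyde | O=Cc1cccc(OCc2ccccc2)c1O | intermediate
3 | 3-(benzyloxy)-2-methoxybenzaldehyde | COc1c(C=O)cccc1OCc1ccccc1 | intermediate
4 | triethyl phosphonoacetate | CCOC(=O)CP(=O)(OCC)OCC | starting material
5 | bromoacetaldehyde diethyl acetal | CCOC(CBr)OCC | starting material
6 | ethyl 2-(diethoxyphosphoryl)-4,4-diethoxybutanoate | CCOC(=O)C(CC(OCC)OCC)P(=O)(OCC)OCC | intermediate
7 | ethyl (E)-2-[3-(benzyloxy)-2-methoxybenzylidene]-4,4-diethoxybutanoate | CCOC(=O)/C(CC(OCC)OCC)=C/c1cccc(OCc2ccccc2)c1OC | intermediate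
8 | ethyl 7-(benzyloxy)-4-ethoxy-8-methoxy-3,4-dihydronaphthalene-2-carboxylate (racemic at C4) | CCOC(=O)C1=Cc2c(OC)c(OCc3ccccc3)ccc2C(OCC)C1 | intermediate
9 | ethyl 7-(benzyloxy)-8-methoxy-2-naphthoate | CCOC(=O)c1ccc2ccc(OCc3ccccc3)c(OC)c2c1 | intermediate
10 | 7-(benzyloxy)-8-methoxy-2-naphthoic acid | OC(=O)c1ccc2ccc(OCc3ccccc3)c(OC)c2c1 | intermediate
11 | (S)-tert-leucinol | CC(C)(C)[C@H](N)CO | starting material
12 | 7-(benzyloxy)-8-methoxy-2-naphthoyl chloride | ClC(=O)c1ccc2ccc(OCc3ccccc3)c(OC)c2c1 | intermediate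
13 | (S)-7-(benzyloxy)-N-(1-hydroxy-3,3-dimethylbutan-2-yl)-8-methoxy-2-naphthamide | CC(C)(C)[C@H](NC(=O)c1ccc2ccc(OCc3ccccc3)c(OC)c2c1)CO | intermediate
14 | (S)-2-[7-(benzyloxy)-8-methoxy-2-naphthamido]-3,3-dimethylbutyl methanesulfonate | CC(C)(C)[C@H](NC(=O)c1ccc2ccc(OCc3ccccc3)c(OC)c2c1)COS(C)(=O)=O | intermediate
15 | (S)-2-[7-(benzyloxy)-8-methoxynaphthalen-2-yl]-4-tert-butyl-4,5-dihydrooxazole | CC(C)(C)[C@H]1COC(=N1)c1ccc2ccc(OCc3ccccc3)c(OC)c2c1 | intermediate
16 | 4-bromo-2-methoxyphenol | COc1cc(Br)ccc1O | starting material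
17 | 1-(benzyloxy)-4-bromo-2-methoxybenzene | COc1cc(Br)ccc1OCc1ccccc1 | intermediate
18 | [4-(benzyloxy)-3-methoxyphenyl]lithium | [Li]c1ccc(OCc2ccccc2)c(OC)c1 | intermediate
19 | lithium azaenolate from aryl addition at C1 (N-lithio ketene N,O-acetal exocyclic at C2, C3=C4 retained, C1 as in 21) | COc1cc([C@H]2c3c(ccc(OCc4ccccc4)c3OC)C=C/C2=C5/N([Li])[C@@H](C(C)(C)C)CO5)ccc1OCc1ccccc1 | intermediate
20 | (S)-2-[(1S,2R)-7-(benzyloxy)-1-[4-(benzyloxy)-3-methoxyphenyl]-8-methoxy-1,2-dihydronaphthalen-2-yl]-4-tert-butyl-4,5-dihydrooxazole (1,2-cis) | COc1cc([C@H]2c3c(ccc(OCc4ccccc4)c3OC)C=C[C@H]2C5=N[C@@H](C(C)(C)C)CO5)ccc1OCc1ccccc1 | intermediate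
21 | (S)-2-[(1S,2S)-7-(benzyloxy)-1-[4-(benzyloxy)-3-methoxyphenyl]-8-methoxy-1,2-dihydronaphthalen-2-yl]-4-tert-butyl-4,5-dihydrooxazole (1,2-trans) | COc1cc([C@H]2c3c(ccc(OCc4ccccc4)c3OC)C=C[C@@H]2C5=N[C@@H](C(C)(C)C)CO5)ccc1OCc1ccccc1 | intermediate
22 | N-methyloxazolinium trifluoromethanesulfonate of 21 | COc1cc([C@H]2c3c(ccc(OCc4ccccc4)c3OC)C=C[C@@H]2C5=[N+](C)[C@@H](C(C)(C)C)CO5)ccc1OCc1ccccc1.[O-]S(=O)(=O)C(F)(F)F | intermediate
23 | (4S)-2-[(1S,2S)-7-(benzyloxy)-1-[4-(benzyloxy)-3-methoxyphenyl]-8-methoxy-1,2-dihydronaphthalen-2-yl]-4-tert-butyl-3-methyloxazolidine (epimers at the aminal carbon) | COc1cc([C@H]2c3c(ccc(OCc4ccccc4)c3OC)C=C[C@@H]2C5N(C)[C@@H](C(C)(C)C)CO5)ccc1OCc1ccccc1 | intermediate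
24 | (1S,2S)-7-(benzyloxy)-1-[4-(benzyloxy)-3-methoxyphenyl]-8-methoxy-1,2-dihydronaphthalene-2-carbaldehyde | COc1cc([C@H]2c3c(ccc(OCc4ccccc4)c3OC)C=C[C@@H]2C=O)ccc1OCc1ccccc1 | intermediate
25 | [(1S,2S)-7-(benzyloxy)-1-[4-(benzyloxy)-3-methoxyphenyl]-8-methoxy-1,2-dihydronaphthalen-2-yl]methanol | COc1cc([C@H]2c3c(ccc(OCc4ccccc4)c3OC)C=C[C@@H]2CO)ccc1OCc1ccccc1 | intermediate
26 | [(1S,2S)-7-(benzyloxy)-1-[4-(benzyloxy)-3-methoxyphenyl]-8-methoxy-1,2-dihydronaphthalen-2-yl]methyl acetate | COc1cc([C@H]2c3c(ccc(OCc4ccccc4)c3OC)C=C[C@@H]2COC(C)=O)ccc1OCc1ccccc1 | intermediate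
27 | C3 dimethyliminium dichlorophosphate of 26 (C3–CH=NMe2 cation) | COc1cc([C@H]2c3c(ccc(OCc4ccccc4)c3OC)C=C(C=[N+](C)C)[C@@H]2COC(C)=O)ccc1OCc1ccccc1.[O-]P(=O)(Cl)Cl | intermediate
28 | [(1S,2R)-7-(benzyloxy)-1-[4-(benzyloxy)-3-methoxyphenyl]-3-formyl-8-methoxy-1,2-dihydronaphthalen-2-yl]methyl acetate | COc1cc([C@H]2c3c(ccc(OCc4ccccc4)c3OC)C=C(C=O)[C@@H]2COC(C)=O)ccc1OCc1ccccc1 | intermediate
29 | [(1S,2R)-3-formyl-7-hydroxy-1-(4-hydroxy-3-methoxyphenyl)-8-methoxy-1,2-dihydronaphthalen-2-yl]methyl acetate (CNP0489020.1) | COc1cc([C@H]2c3c(ccc(O)c3OC)C=C(C=O)[C@@H]2COC(C)=O)ccc1O | target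

**Step count and risks**

Total steps: 15. Longest linear sequence: 13 steps (steps 1, 2, 4–8 and 10–15, from 1 to 29); steps 3 and 9 are side branches.

Steps most likely to fail:

1. Step 10. What may go wrong: slow addition because O7 donates into C1 and the peri methoxy group crowds the approach, poor facial discrimination at C1, or drift of C3=C4 into conjugation with the oxazoline during the C2 equilibration.

2. Step 14. What may go wrong: sluggish attack at C3 next to the substituted C2, competing formylation of an aromatic ring, or acid-promoted isomerisation of the dihydronaphthalene. Fallback (vinyl bromide, then palladium-catalysed formylation): it sets out from acetate 26. NBS in wet THF would give the bromohydrin [(1S,2S)-7-(benzyloxy)-1-[4-(benzyloxy)-3-methoxyphenyl]-3-bromo-4-hydroxy-8-methoxy-1,2,3,4-tetrahydronaphthalen-2-yl]methyl acetate F1 (hydroxyl at the benzylic C4, C3 and C4 unassigned). TsOH in warm toluene would dehydrate it through the C4 cation to the vinyl bromide [(1S,2S)-7-(benzyloxy)-1-[4-(benzyloxy)-3-methoxyphenyl]-3-bromo-8-methoxy-1,2-dihydronaphthalen-2-yl]methyl acetate F2. Reductive carbonylation with Pd(PPh3)4, CO (1 atm) and Bu3SnH in toluene at 50 °C would give enal 28, where the route resumes.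

3. Step 15. What may go wrong: chloride or Lewis-acid attack on the enal, partial loss of the acetate, or incomplete cleavage of the crowded O7 benzyl ether. Fallback (the phenol protecting groups are exchanged before the enal exists): it sets out from acetate 26. BCl3 and pentamethylbenzene at –78 °C would give the bisphenol [(1S,2S)-7-hydroxy-1-(4-hydroxy-3-methoxyphenyl)-8-methoxy-1,2-dihydronaphthalen-2-yl]methyl acetate F3. TBSCl and imidazole in DMF would give the bis(tert-butyldimethylsilyl) ether of that bisphenol F4. Vilsmeier–Haack formylation as in step 14 would give the C3-formyl bis(silyl ether) [(1S,2R)-7-(tert-butyldimethylsilyloxy)-1-[4-(tert-butyldimethylsilyloxy)-3-methoxyphenyl]-3-formyl-8-methoxy-1,2-dihydronaphthalen-2-yl]methyl acetate F5. KHF2 in MeOH at rt would free both phenols without touching the acetate and give target 29.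

**Further compounds**

F1 | step 14 | [(1S,2S)-7-(benzyloxy)-1-[4-(benzyloxy)-3-methoxyphenyl]-3-bromo-4-hydroxy-8-methoxy-1,2,3,4-tetrahydronaphthalen-2-yl]methyl acetate (C3 and C4 unassigned) | COc1cc([C@H]2c3c(ccc(OCc4ccccc4)c3OC)C(O)C(Br)[C@@H]2COC(C)=O)ccc1OCc1ccccc1
F2 | step 14 | [(1S,2S)-7-(benzyloxy)-1-[4-(benzyloxy)-3-methoxyphenyl]-3-bromo-8-methoxy-1,2-dihydronaphthalen-2-yl]methyl acetate | COc1cc([C@H]2c3c(ccc(OCc4ccccc4)c3OC)C=C(Br)[C@@H]2COC(C)=O)ccc1OCc1ccccc1
F3 | step 15 | [(1S,2S)-7-hydroxy-1-(4-hydroxy-3-methoxyphenyl)-8-methoxy-1,2-dihydronaphthalen-2-yl]methyl acetate | COc1cc([C@H]2c3c(ccc(O)c3OC)C=C[C@@H]2COC(C)=O)ccc1O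
F4 | step 15 | [(1S,2S)-7-(tert-butyldimethylsilyloxy)-1-[4-(tert-butyldimethylsilyloxy)-3-methoxyphenyl]-8-methoxy-1,2-dihydronaphthalen-2-yl]methyl acetate | COc1cc([C@H]2c3c(ccc(O[Si](C)(C)C(C)(C)C)c3OC)C=C[C@@H]2COC(C)=O)ccc1O[Si](C)(C)C(C)(C)C
F5 | step 15 | [(1S,2R)-7-(tert-butyldimethylsilyloxy)-1-[4-(tert-butyldimethylsilyloxy)-3-methoxyphenyl]-3-formyl-8-methoxy-1,2-dihydronaphthalen-2-yl]methyl acetate | COc1cc([C@H]2c3c(ccc(O[Si](C)(C)C(C)(C)C)c3OC)C=C(C=O)[C@@H]2COC(C)=O)ccc1O[Si](C)(C)C(C)(C)C
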